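The data were generated by integration with constants of no real substance; noise was put on by code.

The pitfall with early readings is that a rate constant fitted to them goes on running for as long as the clock is set, whether or not the flask does. In the earlier runs free monomer stood at 87.9 % or higher at every last reading, so the reckoning for Tuesday's and Saturday's had to reach well beyond what had been seen.

| flask | free monomer | initiator | temperature | remark | time |
|---|---|---|---|---|---|
| zeta | 0.38 M | 0.38 mM | −5 °C | run made earlier |  |
| gamma | 0.38 M | 0.57 mM | 20 °C | run made earlier |  |
| epsilon | 0.57 M | 0.76 mM | −5 °C | run made earlier |  |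
| Thursday's | 0.38 M | 0.76 mM | 0 °C |  | 15 min |
| Tuesday's | 0.38 M | 0.76 mM | 20 °C |  | 15 min |
| Saturday's | 0.38 M | 0.76 mM | 40 °C |  | 15 min |

- zeta (time / min: monomer in chains / %, free monomer / %): 2.50: 0.9, 99.6; 5.00: 0.3, 99.1; 6.00: 1.0, 99.4; 10.0: 2.1, 97.5
- gamma (time / min: monomer in chains / %, free monomer / %): 0.250: 0.2, 100.3; 0.500: 1.6, 99.4; 1.33: 2.4, 96.6; 4.00: 13.4, 87.9
- epsilon (time / min: monomer in chains / %, free monomer / %): 0.667: 0, 99.0; 1.50: 0.6, 100.0; 4.00: 2.0, 99.0; 10.0: 5.4, 94.5

(standard deviation of a reading: 0.5 percentage points)

* the flask that comes out highest in amount of monomer in chains, in percent of the free monomer charged, or "all alike" when all lie within 1.5 percentage points (Thursday's / Tuesday's / Saturday's / all alike)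
* monomer in chains at the end, in percent of the free monomer charged, Thursday's
* monomer in chains at the end, in percent of the free monomer charged, Tuesday's
* monomer in chains at the end, in percent of the free monomer charged, Saturday's



Free monomer and monomer in chains added up closely to the charge, so I followed the loss of free monomer and treated it as pseudo-first-order. The epsilon run, charged with 0.76 mM of initiator like the new flasks, gave a constant of 0.00566 /min from its last reading at −5 °C. The zeta run, with 0.38 mM of initiator and also with 0.38 M of free monomer against the 0.57 M of the epsilon run, gave 0.00253 /min, roughly half of that, so, assuming that a first-order constant does not depend on the charge of free monomer, I took the constant as proportional to c(initiator), knowing that these readings carry their scatter. Scaled to 0.76 mM, the gamma run gave 0.0430 /min at 20 °C, a factor of 7.60 above the cold value. With the same proportional rise per degree, I reached 0.00849 /min at 0 °C and 0.218 /min at 40 °C.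

I then counted in the monomer lifetime, one over that constant, the time in which free monomer falls by a factor e. For Thursday's it came to 118 min, for Tuesday's to 23.3 min, and for Saturday's to 4.59 min. So 15 min counted 0.127, 0.645 and 3.27 lifetimes, and my reckoning put monomer in chains at 11.9 %, 47.5 % and 96.2 %. The forecast said 11 %, 48 % and 88 %, with Saturday's highest, and the two differed on Saturday's, where the forecast wrote “I therefore shade Saturday's value down and keep its range wide”.

The flasks gave 12.9 %, 44.3 % and 40.4 %, with Tuesday's highest.

    free monomer + living end → monomer in chains + living end, rate k1*[living end]*[free monomer] (k = 1.40 /M/s, Ea = 55.0 kJ/mol)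
    living end → dead end (k = 0.00110 /s, Ea = 79.0 kJ/mol)
    free monomer + initiator → living end + monomer in chains (k = 0.0480 /M/s, Ea = 44.0 kJ/mol)
    (constants at 20 °C)

Saturday's free monomer stood at 60.3 % after 7.50 min and still at 59.6 % after 15.0 min, which is 0.518 lifetimes, or 2.38 min of reckoned work. It stopped there because its living ends turned into dead ends: with that step struck out, Saturday's gave 98.1 % instead of 40.4 %. A flask the same as Tuesday's but charged with 0.0030 M of initiator had a reckoned lifetime of 5.89 min, so 15 min counted 2.55 lifetimes and left 7.83 % free monomer by my count, and that flask held 10.1 % at the end.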